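## Retrosynthetic overview

- The strategy rests on ring A: the two prenyl CH2 groups sit on C6 and C8, the two carbons flanking the C7 hydroxyl. Each CH2–CH= bond (C1''–C2'') is cut to an ortho-quinone methide (C7=O with an exocyclic CH2 at C6 or C8) and a 2-methylpropenylboron nucleophile.
- Both quinone methides are released in turn from one phenol, the 6,8-bis(dimethylaminomethyl)-7-hydroxyflavanone 12, made by double Mannich reaction of 7-hydroxyflavanone 9 with dimethylmethyleneiminium iodide.
- The C2–aryl bond and the C2 stereocentre come from a rhodium-catalysed asymmetric 1,4-addition of ring B boronic acid 5 (from 4-bromoresorcinol) to silylated 7-hydroxychromone 7.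
- No ring is formed in the route: rings A and C arrive together in 7-hydroxychromone and ring B in 4-bromoresorcinol. The two MOM groups on ring B come off last.

Key step: step 7

Assumption (step 4): the (S)-antipode of MeO-F12-BIPHEP, (S)-2,2'-bis[bis(3,4,5-trifluorophenyl)phosphino]-6,6'-dimethoxy-1,1'-biphenyl, is taken to give (2S) by analogy with cyclic enones; the sense is to be confirmed on the first run and the (R)-ligand used if needed.

Assumption (step 7): the C8 arm is written as reacting first; the order of the two arms does not change the product.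

## Route

Step 1
Reactants: 1 4-bromoresorcinol
Product: 2 1-bromo-2,4-bis(methoxymethoxy)benzene
Conditions: NaH (2.4 equiv), MOMCl (2.4 equiv), DMF, 0 °C to rt
Reagents that add atoms: chloromethyl methyl ether, COCCl
Why: O-alkylation of the two sodium phenoxides with the reactive chloromethyl ether (Williamson-type acetal protection) should proceed cleanly, the aryl bromide being inert.

Step 2
Reactants: 2 1-bromo-2,4-bis(methoxymethoxy)benzene
Product: 5 [2,4-bis(methoxymethoxy)phenyl]boronic acid, via aryllithium 3 (not isolated), via lithium aryltriisopropoxyborate 4 (not isolated)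
Conditions: n-BuLi (1.05 equiv), THF, −78 °C; B(Oi-Pr)3 (1.5 equiv), −78 °C to rt; sat. aq NH4Cl
Reagents that add atoms: triisopropyl borate, CC(C)OB(OC(C)C)OC(C)C; water, O
Why: Bromine–lithium exchange at −78 °C is faster than any attack on the MOM acetals and gives an aryllithium stabilised by the ortho OMOM group, which is trapped by the borate ester and hydrolysed under mild, MOM-safe work-up (lithiation–borylation).

Step 3
Reactants: 6 7-hydroxy-4H-chromen-4-one
Product: 7 7-(triisopropylsilyloxy)-4H-chromen-4-one
Conditions: i-Pr3SiCl (1.2 equiv), imidazole (2 equiv), DMF, rt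
Reagents that add atoms: chlorotriisopropylsilane, CC(C)[Si](Cl)(C(C)C)C(C)C
Why: Imidazole-promoted silylation of the acidic C7 phenol masks the hydroxyl, which as a phenoxide would deactivate the enone, as a bulky silyl ether that should survive the base-free next step.

Step 4
Reactants: 7 7-(triisopropylsilyloxy)-4H-chromen-4-one; 5 [2,4-bis(methoxymethoxy)phenyl]boronic acid
Product: 8 (2S)-2-[2,4-bis(methoxymethoxy)phenyl]-7-(triisopropylsilyloxy)chroman-4-one
Conditions: [Rh(OH)(cod)]2 (2.5 mol%), (S)-MeO-F12-BIPHEP (5.5 mol%), 5 (3 equiv, in portions), PhMe/H2O (10:1), 30 °C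
Reagents that add atoms: none
Why: Rhodium-catalysed asymmetric 1,4-addition of an arylboronic acid to a chromone (Hayashi–Miyaura reaction) transfers the aryl group from boron to the hydroxo complex of monovalent rhodium, inserts the C2=C3 bond enantioface-selectively and protonates the rhodium enolate with water, so the electron-poor chiral bisphosphine sets C2 as S while the base-free medium spares the silyl ether and avoids ring-opening.

Step 5
Reactants: 8 (2S)-2-[2,4-bis(methoxymethoxy)phenyl]-7-(triisopropylsilyloxy)chroman-4-one
Product: 9 (2S)-2-[2,4-bis(methoxymethoxy)phenyl]-7-hydroxychroman-4-one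
Conditions: Bu4NF (1.1 equiv), AcOH (1.2 equiv), THF, 0 °C
Reagents that add atoms: none
Why: Fluoride cleaves the aryl silyl ether quickly, and the acetic acid buffer keeps the medium from becoming basic enough to open the flavanone by retro-oxa-Michael reaction, so C2 and the MOM ethers should be untouched.

Step 6
Reactants: 9 (2S)-2-[2,4-bis(methoxymethoxy)phenyl]-7-hydroxychroman-4-one; 10 dimethylmethyleneiminium iodide
Product: 12 (2S)-2-[2,4-bis(methoxymethoxy)phenyl]-6,8-bis[(dimethylamino)methyl]-7-hydroxychroman-4-one, via 8-(dimethylaminomethyl) phenol 11 (not isolated)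
Conditions: 10 (2.5 equiv), K2CO3 (3 equiv), CH2Cl2, rt to 35 °C
Reagents that add atoms: dimethylmethyleneiminium iodide 10, C=[N+](C)C.[I-]
Why: Phenoxide-directed ortho-aminomethylation (Mannich reaction with a preformed iminium salt) should place carbon at C8 and then C6, the only free positions ortho to the C7 oxygen since the para position C4a is substituted, while the MOM-capped ring B and the non-enolised C3 are far weaker nucleophiles.

Step 7
Reactants: 12 (2S)-2-[2,4-bis(methoxymethoxy)phenyl]-6,8-bis[(dimethylamino)methyl]-7-hydroxychroman-4-one; 13 (2-methylprop-1-enyl)boronic acid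
Product: 17 (2S)-2-[2,4-bis(methoxymethoxy)phenyl]-7-hydroxy-6,8-bis(3-methylbut-2-enyl)chroman-4-one, via C8 ortho-quinone methide 14 (not isolated), via 8-prenyl-6-(dimethylaminomethyl) phenol 15 (not isolated), via C6 ortho-quinone methide 16 (not isolated)
Conditions: 13 (5 equiv), PhMe, 110 °C, slow Ar sweep through the condenser; then pH 7 aqueous work-up
Reagents that add atoms: (2-methylprop-1-enyl)boronic acid 13, CC(C)=CB(O)O
Why: Proposed new method: the phenol and the boronic acid should condense to an aryloxyboron species in which the nitrogen of an ortho CH2NMe2 arm coordinates boron (six-membered O–B–N chelate), so that loss of the amine, driven by heat and by removal of volatile Me2NH in the gas stream, gives ortho-quinone methide 14 with boron held on the C7 oxygen; the 2-methylpropenyl group then migrates from tetracoordinate boron to the exocyclic CH2 through a six-membered transition state, the arene is restored, and after B–O exchange the same sequence runs at the second arm via 15 and 16. The closest known reaction types are the thermal generation of ortho-quinone methides from phenolic Mannich bases with trapping by carbon nucleophiles, the 1,4-addition of alkenylboronic acids and boronates to ortho-quinone methides, and the Petasis borono-Mannich reaction, in which a phenoxide-bound boron delivers an alkenyl group in the same way; what has not been shown is the twofold run on one phenol that also carries an aryl ketone. No ring is closed and no stereocentre is formed: C2 is a spectator whose configuration should hold because no strong base is present and the liberated amine is swept out or bound by the excess boronic acid. The step needs chemoselectivity for carbon 1,4-addition over dimerisation of the quinone methide, which the intramolecular alkenyl delivery from oxygen-bound boron and the excess of 13 should secure, re-addition of Me2NH being reversible and unproductive. Regiochemistry is fixed beforehand, since the CH2 carbons already sit on C6 and C8 and the alkenyl carbon that leaves boron is the one that bonds, so only the linear 3-methylbut-2-enyl group can form, and the non-basic boron reagent leaves the C4 ketone and the MOM acetals alone.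

Step 8
Reactants: 17 (2S)-2-[2,4-bis(methoxymethoxy)phenyl]-7-hydroxy-6,8-bis(3-methylbut-2-enyl)chroman-4-one
Product: 18 (2S)-2-(2,4-dihydroxyphenyl)-7-hydroxy-6,8-bis(3-methylbut-2-enyl)chroman-4-one (CNP0318833.1)
Conditions: 3 M aq HCl/MeOH (1:10), 30 °C, stopped at full conversion
Reagents that add atoms: none
Why: Acid-catalysed acetal exchange with methanol removes both aryl MOM ethers as dimethoxymethane, and the low temperature and short exposure are chosen to keep the prenyl groups from cyclising onto the C7 hydroxyl and to keep C2 intact.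

## Compound list

1 | 4-bromoresorcinol (4-bromobenzene-1,3-diol) | Oc1ccc(Br)c(O)c1 | starting material
2 | 1-bromo-2,4-bis(methoxymethoxy)benzene | COCOc1ccc(Br)c(OCOC)c1 | intermediate
3 | [2,4-bis(methoxymethoxy)phenyl]lithium (formed in the flask, step 2) | [Li]c1ccc(OCOC)cc1OCOC | intermediate
4 | lithium [2,4-bis(methoxymethoxy)phenyl]tri(propan-2-yloxy)borate (formed in the flask, step 2) | [Li+].CC(C)O[B-](OC(C)C)(OC(C)C)c1ccc(OCOC)cc1OCOC | intermediate
5 | [2,4-bis(methoxymethoxy)phenyl]boronic acid | OB(O)c1ccc(OCOC)cc1OCOC | intermediate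
6 | 7-hydroxy-4H-chromen-4-one | O=c1ccoc2cc(O)ccc12 | starting material
7 | 7-(triisopropylsilyloxy)-4H-chromen-4-one | CC(C)[Si](Oc1ccc2c(c1)occc2=O)(C(C)C)C(C)C | intermediate
8 | (2S)-2-[2,4-bis(methoxymethoxy)phenyl]-7-(triisopropylsilyloxy)chroman-4-one | CC(C)[Si](Oc1ccc2c(c1)O[C@H](c1ccc(OCOC)cc1OCOC)CC2=O)(C(C)C)C(C)C | intermediate
9 | (2S)-2-[2,4-bis(methoxymethoxy)phenyl]-7-hydroxychroman-4-one | Oc1ccc2c(c1)O[C@H](c1ccc(OCOC)cc1OCOC)CC2=O | intermediate
10 | dimethylmethyleneiminium iodide | C=[N+](C)C.[I-] | starting material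
11 | (2S)-2-[2,4-bis(methoxymethoxy)phenyl]-8-[(dimethylamino)methyl]-7-hydroxychroman-4-one (formed in the flask, step 6) | CN(C)Cc1c(O)ccc2c1O[C@H](c1ccc(OCOC)cc1OCOC)CC2=O | intermediate
12 | (2S)-2-[2,4-bis(methoxymethoxy)phenyl]-6,8-bis[(dimethylamino)methyl]-7-hydroxychroman-4-one | CN(C)Cc1cc2c(c(CN(C)C)c1O)O[C@H](c1ccc(OCOC)cc1OCOC)CC2=O | intermediate
13 | (2-methylprop-1-enyl)boronic acid | CC(C)=CB(O)O | starting material
14 | (2S)-2-[2,4-bis(methoxymethoxy)phenyl]-6-[(dimethylamino)methyl]-8-methylidene-2,3-dihydrochromene-4,7-dione, the C8 ortho-quinone methide (formed in the flask, step 7) | CN(C)CC1=CC2=C(C(=C)C1=O)O[C@H](c1ccc(OCOC)cc1OCOC)CC2=O | intermediate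
15 | (2S)-2-[2,4-bis(methoxymethoxy)phenyl]-6-[(dimethylamino)methyl]-7-hydroxy-8-(3-methylbut-2-enyl)chroman-4-one (formed in the flask, step 7) | CN(C)Cc1cc2c(c(CC=C(C)C)c1O)O[C@H](c1ccc(OCOC)cc1OCOC)CC2=O | intermediate
16 | (2S)-2-[2,4-bis(methoxymethoxy)phenyl]-6-methylidene-8-(3-methylbut-2-enyl)-2,3-dihydrochromene-4,7-dione, the C6 ortho-quinone methide (formed in the flask, step 7) | C=C1C=C2C(=C(CC=C(C)C)C1=O)O[C@H](c1ccc(OCOC)cc1OCOC)CC2=O | intermediate
17 | (2S)-2-[2,4-bis(methoxymethoxy)phenyl]-7-hydroxy-6,8-bis(3-methylbut-2-enyl)chroman-4-one | CC(C)=CCc1cc2c(c(CC=C(C)C)c1O)O[C@H](c1ccc(OCOC)cc1OCOC)CC2=O | intermediate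
18 | (2S)-2-(2,4-dihydroxyphenyl)-7-hydroxy-6,8-bis(3-methylbut-2-enyl)chroman-4-one | CC(C)=CCc1cc2c(c(CC=C(C)C)c1O)O[C@H](c1ccc(O)cc1O)CC2=O | target

## Step count and risks

Total step count: 8. Longest linear sequence: 7 steps (steps 1, 2, 4, 5, 6, 7, 8 from 4-bromoresorcinol).

**Step 7 (most likely to fail).** Amine loss may be too slow at a temperature the flavanone tolerates, the quinone methide may dimerise or be intercepted before the alkenyl group is transferred, or C2 may epimerise by ring-opening under heat and amine. The fallback uses known chemistry, sets out from 9 and comes back at 18. Phenol 9 is iodinated at both ortho positions (I2, NaHCO3, THF/H2O) to give (2S)-2-[2,4-bis(methoxymethoxy)phenyl]-7-hydroxy-6,8-diiodochroman-4-one F1. The C7 hydroxyl is capped (MOMCl, i-Pr2NEt, CH2Cl2) to give (2S)-2-[2,4-bis(methoxymethoxy)phenyl]-6,8-diiodo-7-(methoxymethoxy)chroman-4-one F2. Twofold Stille coupling with tributyl(3-methylbut-2-enyl)stannane (Pd(PPh3)4, DMF, 90 °C), which is known to give mainly the linear prenyl arene, gives (2S)-2-[2,4-bis(methoxymethoxy)phenyl]-7-(methoxymethoxy)-6,8-bis(3-methylbut-2-enyl)chroman-4-one F3. The acid of step 8 then removes all three MOM groups and gives 18.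

**Step 4.** Protodeboronation of the electron-rich, ortho-substituted boronic acid may outrun the slow insertion of the chromone, or facial selectivity may be poor with the ortho OMOM group. The fallback sets out from 2 and 7 and comes back at 8. Bromide 2 is converted with Mg in THF into [2,4-bis(methoxymethoxy)phenyl]magnesium bromide F4, which is added to chromone 7 with CuBr·SMe2 (10 mol%) and Me3SiCl at −78 °C. This gives the racemic silyl enol ether 2-[2,4-bis(methoxymethoxy)phenyl]-7-(triisopropylsilyloxy)-4-(trimethylsilyloxy)-2H-chromene F5, which is hydrolysed on work-up to racemic 2-[2,4-bis(methoxymethoxy)phenyl]-7-(triisopropylsilyloxy)chroman-4-one F6. Preparative HPLC on a chiral stationary phase separates F6 into 8 and its antipode (2R)-2-[2,4-bis(methoxymethoxy)phenyl]-7-(triisopropylsilyloxy)chroman-4-one F7, which is discarded.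

**Step 8.** Under Brønsted acid a prenyl group may cyclise onto the C7 hydroxyl (chroman formation), and the C2 configuration may erode by ionisation of the C2–O1 bond, which is benzylic to an aryl ring carrying ortho and para oxygens. The fallback sets out from 17 and comes back at 18. Compound 17 is treated with Me3SiOTf and 2,2'-bipyridyl in CH2Cl2 at 0 °C, which should exchange the aryl MOM ethers for trimethylsilyl ethers without free protic acid (the C7 hydroxyl is expected to be silylated as well). This gives (2S)-2-[2,4-bis(trimethylsilyloxy)phenyl]-6,8-bis(3-methylbut-2-enyl)-7-(trimethylsilyloxy)chroman-4-one F8. Water added to the same flask then hydrolyses the silyl ethers to 18.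

## Further compounds

F1 | step 7 | (2S)-2-[2,4-bis(methoxymethoxy)phenyl]-7-hydroxy-6,8-diiodochroman-4-one | Oc1c(I)cc2c(c1I)O[C@H](c1ccc(OCOC)cc1OCOC)CC2=O
F2 | step 7 | (2S)-2-[2,4-bis(methoxymethoxy)phenyl]-6,8-diiodo-7-(methoxymethoxy)chroman-4-one | COCOc1c(I)cc2c(c1I)O[C@H](c1ccc(OCOC)cc1OCOC)CC2=O
F3 | step 7 | (2S)-2-[2,4-bis(methoxymethoxy)phenyl]-7-(methoxymethoxy)-6,8-bis(3-methylbut-2-enyl)chroman-4-one | COCOc1c(CC=C(C)C)cc2c(c1CC=C(C)C)O[C@H](c1ccc(OCOC)cc1OCOC)CC2=O
F4 | step 4 | [2,4-bis(methoxymethoxy)phenyl]magnesium bromide | COCOc1ccc([Mg]Br)c(OCOC)c1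
F5 | step 4 | 2-[2,4-bis(methoxymethoxy)phenyl]-7-(triisopropylsilyloxy)-4-(trimethylsilyloxy)-2H-chromene (racemic) | CC(C)[Si](Oc1ccc2c(c1)OC(c1ccc(OCOC)cc1OCOC)C=C2O[Si](C)(C)C)(C(C)C)C(C)C
F6 | step 4 | 2-[2,4-bis(methoxymethoxy)phenyl]-7-(triisopropylsilyloxy)chroman-4-one (racemic) | CC(C)[Si](Oc1ccc2c(c1)OC(c1ccc(OCOC)cc1OCOC)CC2=O)(C(C)C)C(C)C
F7 | step 4 | (2R)-2-[2,4-bis(methoxymethoxy)phenyl]-7-(triisopropylsilyloxy)chroman-4-one | CC(C)[Si](Oc1ccc2c(c1)O[C@@H](c1ccc(OCOC)cc1OCOC)CC2=O)(C(C)C)C(C)C
F8 | step 8 | (2S)-2-[2,4-bis(trimethylsilyloxy)phenyl]-6,8-bis(3-methylbut-2-enyl)-7-(trimethylsilyloxy)chroman-4-one | CC(C)=CCc1cc2c(c(CC=C(C)C)c1O[Si](C)(C)C)O[C@H](c1ccc(O[Si](C)(C)C)cc1O[Si](C)(C)C)CC2=O
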